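**Retrosynthetic overview**
Rings: A is the terminal 2,4-dihydroxy-6-methylbenzoyl ring, B the central 2-methoxy-6-methyl-4-oxybenzoyl ring, and C the methyl orsellinate end. C is bought, and B and then A are grown de novo.
Neither depside C(=O)–O bond is made from a di-ortho-substituted benzoic acid. Each is first laid down as an unhindered aryl but-2-ynoate, whose alkyne carbons become C1 (acyl-bearing) and C6 (methyl-bearing) of the new benzoyl ring.
Ring B comes from the 4-O-but-2-ynoate of methyl orsellinate and 1-methoxy-3-silyloxy-5,5-dimethylcyclohexa-1,3-diene. A Diels–Alder/retro-Diels–Alder sequence (loss of isobutene) forms C1–C2 and C5–C6; the diene C–OMe becomes C2–OMe and the diene C–OSi becomes C4–OH, the only unchelated phenol.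
Ring A comes from the but-2-ynoate of that C4–OH and the bis(silyl enol ether) of dimedone, by the same benzannulation. No lasting protecting group is used.

Key step: step 4

Remark: the SMILES holds no stereocentre and no configurationally stable axis, so the target is achiral and no enantiocontrol is needed. The bridgehead stereocentres of the two transient cycloadducts are racemic and vanish on aromatisation.

Step 1
Reactants: 1 3-methoxy-5,5-dimethylcyclohex-2-en-1-one
Product: 3 1-methoxy-5,5-dimethyl-3-(trimethylsilyloxy)cyclohexa-1,3-diene, via lithium α′-dienolate 2 (not isolated)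
Conditions: LDA (1.1 equiv), THF, −78 °C; TMSCl (1.3 equiv), −78 °C to rt; pentane, filtration, distillation
Reagents that add atoms: chlorotrimethylsilane, C[Si](C)(C)Cl; lithium diisopropylamide, [Li+].CC(C)[N-]C(C)C (its Li stays only in 2)
Why: Kinetic α′-enolisation of a vinylogous ester (deprotonation at C6, not at the γ-carbon C4) followed by O-silylation should place OMe on a diene terminus and OSiMe3 on the inner carbon, which is the code for the 2-OMe/4-OH pattern of ring B.

Step 2
Reactants: 4 dimedone (5,5-dimethylcyclohexane-1,3-dione)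
Product: 5 5,5-dimethyl-1,3-bis(trimethylsilyloxy)cyclohexa-1,3-diene
Conditions: TMSOTf (2.2 equiv), Et3N (2.6 equiv), Et2O, 0 °C to rt; phase separation, distillation
Reagents that add atoms: trimethylsilyl trifluoromethanesulfonate, C[Si](C)(C)OS(=O)(=O)C(F)(F)F
Why: Soft double enolisation/O-silylation of a 1,3-diketone should work cleanly because 4 is symmetric, so either direction of the second enolisation gives the same 1,3-diene.

Step 3
Reactants: 6 methyl orsellinate (methyl 2,4-dihydroxy-6-methylbenzoate); 7 but-2-ynoic acid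
Product: 8 methyl 4-(but-2-ynoyloxy)-2-hydroxy-6-methylbenzoate
Conditions: DCC (1.1 equiv), DMAP (5 mol %), CH2Cl2, 0 °C to rt
Reagents that add atoms: none
Why: In this Steglich esterification the 2-OH is hydrogen-bonded to and flanked by the ester, so only the 4-OH should be acylated, and the linear ynoic acid is an unhindered acyl donor.

Step 4
Reactants: 8 methyl 4-(but-2-ynoyloxy)-2-hydroxy-6-methylbenzoate; 3 1-methoxy-5,5-dimethyl-3-(trimethylsilyloxy)cyclohexa-1,3-diene
Product: 12 methyl 2-hydroxy-4-[(4-hydroxy-2-methoxy-6-methylbenzoyl)oxy]-6-methylbenzoate, via silyl ether of the ynoate 9 (not isolated), via bicyclo[2.2.2]octadiene adduct 10 (not isolated), via bis-silylated didepside 11 (not isolated)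
Conditions: BSA (1.5 equiv), o-xylene, 60 °C, 1 h; 3 (3 equiv), 145 °C, 24–48 h; then 1 M HCl, THF, 0 °C to rt
Reagents that add atoms: N,O-bis(trimethylsilyl)acetamide, CC(=N[Si](C)(C)C)O[Si](C)(C)C (its SiMe3 group stays only in 9, 10 and 11)
Why: The electron-rich diene 3 adds across the C≡C of the aryl ynoate in a thermal, normal-electron-demand intermolecular [4+2] cycloaddition that closes the new six-membered carbocycle as the bicyclo[2.2.2]octa-2,5-diene 10 (new bonds C1–C2 and C5–C6 of ring B), and 10 then expels its CH2–CMe2 bridge as 2-methylpropene in a retro-[4+2] step driven by aromatisation, i.e. an Alder–Rickert sequence. The closest known reaction type is the Diels–Alder/retro-Diels–Alder benzannulation of β-alkyl ynoates, macrocyclic ones included, with dimedone-derived 1,3-dioxygenated cyclohexadienes, which gives 6-alkylresorcylates at 140–160 °C. The selectivity needed is regiochemical: both donors of 3 raise the HOMO coefficient at the unsubstituted terminus C4, which bonds to the β-carbon (C–CH3) of the ynoate, so that C1(OMe) ends next to the acyl-bearing carbon (C2–OMe), C3(OSiMe3) para to it (C4–O) and the methyl group at C6. No stereocentre has to be controlled, since the two bridgeheads of racemic 10 are erased on extrusion. Capping the chelated 2-OH of ring C with BSA removes the only proton source that could destroy the diene and the only phenol that could transacylate at 145 °C, and the aryl ester makes the ynoate a better dienophile than the alkyl ynoates of the precedent. The mild acid work-up should cleave both aryl silyl ethers but no ester, so that 12 carries exactly one unchelated phenol, the site of the next ynoate.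

Step 5
Reactants: 12 methyl 2-hydroxy-4-[(4-hydroxy-2-methoxy-6-methylbenzoyl)oxy]-6-methylbenzoate; 7 but-2-ynoic acid
Product: 13 methyl 4-{[4-(but-2-ynoyloxy)-2-methoxy-6-methylbenzoyl]oxy}-2-hydroxy-6-methylbenzoate
Conditions: DCC (1.1 equiv), DMAP (5 mol %), CH2Cl2, 0 °C
Reagents that add atoms: none
Why: This Steglich esterification should take place only at the free 4-OH of ring B, because the sole other hydroxyl (2-OH of ring C) is chelated and hindered, and the low temperature and low DMAP loading spare the existing depside bond.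

Step 6
Reactants: 13 methyl 4-{[4-(but-2-ynoyloxy)-2-methoxy-6-methylbenzoyl]oxy}-2-hydroxy-6-methylbenzoate; 5 5,5-dimethyl-1,3-bis(trimethylsilyloxy)cyclohexa-1,3-diene
Product: 17 methyl 4-({4-[(2,4-dihydroxy-6-methylbenzoyl)oxy]-2-methoxy-6-methylbenzoyl}oxy)-2-hydroxy-6-methylbenzoate (CNP0563156.0), via silyl ether of the didepside ynoate 14 (not isolated), via bicyclo[2.2.2]octadiene adduct 15 (not isolated), via tris-silylated tridepside 16 (not isolated)
Conditions: BSA (1.5 equiv), o-xylene, 60 °C, 1 h; 5 (3 equiv), 145 °C, 24–48 h; then 1 M HCl, THF, 0 °C to rt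
Reagents that add atoms: N,O-bis(trimethylsilyl)acetamide, CC(=N[Si](C)(C)C)O[Si](C)(C)C (its SiMe3 group stays only in 14, 15 and 16)
Why: The same Alder–Rickert benzannulation (Diels–Alder, then retro-Diels–Alder loss of 2-methylpropene), in which terminus C4 of the bis(silyloxy) diene again bonds to the C–CH3 carbon of the ynoate, should deliver ring A with both oxygens as silyl ethers that fall off in the acid work-up, and no stereocentre of racemic 15 survives.

**Compound list**
1 | 3-methoxy-5,5-dimethylcyclohex-2-en-1-one | COC1=CC(=O)CC(C)(C)C1 | starting material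
2 | lithium 3-methoxy-5,5-dimethylcyclohexa-1,3-dien-1-olate type α′-dienolate of 1 (O⁻ on the former C=O carbon, new C=C to former C6) | [Li+].COC1=CC([O-])=CC(C)(C)C1 | intermediate
3 | 1-methoxy-5,5-dimethyl-3-(trimethylsilyloxy)cyclohexa-1,3-diene | COC1=CC(O[Si](C)(C)C)=CC(C)(C)C1 | intermediate
4 | dimedone (5,5-dimethylcyclohexane-1,3-dione) | CC1(C)CC(=O)CC(=O)C1 | starting material
5 | 5,5-dimethyl-1,3-bis(trimethylsilyloxy)cyclohexa-1,3-diene | C[Si](C)(C)OC1=CC(O[Si](C)(C)C)=CC(C)(C)C1 | intermediate
6 | methyl orsellinate (methyl 2,4-dihydroxy-6-methylbenzoate) | COC(=O)c1c(C)cc(O)cc1O | starting material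
7 | but-2-ynoic acid | CC#CC(=O)O | starting material
8 | methyl 4-(but-2-ynoyloxy)-2-hydroxy-6-methylbenzoate | COC(=O)c1c(C)cc(OC(=O)C#CC)cc1O | intermediate
9 | methyl 4-(but-2-ynoyloxy)-6-methyl-2-(trimethylsilyloxy)benzoate | COC(=O)c1c(C)cc(OC(=O)C#CC)cc1O[Si](C)(C)C | intermediate
10 | 4-(methoxycarbonyl)-3-methyl-5-(trimethylsilyloxy)phenyl 1-methoxy-3,8,8-trimethyl-5-(trimethylsilyloxy)bicyclo[2.2.2]octa-2,5-diene-2-carboxylate (racemic, the cage allows one diastereomer only) | COC12CC(C)(C)C(C(O[Si](C)(C)C)=C1)C(C)=C2C(=O)Oc1cc(C)c(C(=O)OC)c(O[Si](C)(C)C)c1 | intermediate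
11 | methyl 4-{[2-methoxy-6-methyl-4-(trimethylsilyloxy)benzoyl]oxy}-6-methyl-2-(trimethylsilyloxy)benzoate | COC(=O)c1c(C)cc(OC(=O)c2c(C)cc(O[Si](C)(C)C)cc2OC)cc1O[Si](C)(C)C | intermediate
12 | methyl 2-hydroxy-4-[(4-hydroxy-2-methoxy-6-methylbenzoyl)oxy]-6-methylbenzoate | COC(=O)c1c(C)cc(OC(=O)c2c(C)cc(O)cc2OC)cc1O | intermediate
13 | methyl 4-{[4-(but-2-ynoyloxy)-2-methoxy-6-methylbenzoyl]oxy}-2-hydroxy-6-methylbenzoate | COC(=O)c1c(C)cc(OC(=O)c2c(C)cc(OC(=O)C#CC)cc2OC)cc1O | intermediate
14 | methyl 4-{[4-(but-2-ynoyloxy)-2-methoxy-6-methylbenzoyl]oxy}-6-methyl-2-(trimethylsilyloxy)benzoate | COC(=O)c1c(C)cc(OC(=O)c2c(C)cc(OC(=O)C#CC)cc2OC)cc1O[Si](C)(C)C | intermediate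
15 | 3,8,8-trimethyl-1,5-bis(trimethylsilyloxy)bicyclo[2.2.2]octa-2,5-diene-2-carboxylate of the ring B 4-OH of silylated 12 (racemic, one diastereomer possible) | C[Si](C)(C)OC12CC(C)(C)C(C(O[Si](C)(C)C)=C1)C(C)=C2C(=O)Oc1cc(C)c(C(=O)Oc2cc(C)c(C(=O)OC)c(O[Si](C)(C)C)c2)c(OC)c1 | intermediate
16 | tris(trimethylsilyl) ether of 17 (ring A 2-O and 4-O, ring C 2-O) | COC(=O)c1c(C)cc(OC(=O)c2c(C)cc(OC(=O)c3c(C)cc(O[Si](C)(C)C)cc3O[Si](C)(C)C)cc2OC)cc1O[Si](C)(C)C | intermediate
17 | methyl 4-({4-[(2,4-dihydroxy-6-methylbenzoyl)oxy]-2-methoxy-6-methylbenzoyl}oxy)-2-hydroxy-6-methylbenzoate (CNP0563156.0, achiral) | COC(=O)c1c(C)cc(OC(=O)c2c(C)cc(OC(=O)c3c(C)cc(O)cc3O)cc2OC)cc1O | target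

**Step count**
Total steps: 6. Longest linear sequence: 4 (steps 3, 4, 5, 6 from 6; equally steps 1, 4, 5, 6 from 1).

**Steps most likely to fail**

Step 4. The cycloaddition to a disubstituted ynoate may be so slow that thermal decay or protodesilylation of the diene outruns it, the isobutene extrusion may stay incomplete, or regiocontrol may erode. The fallback gives up the ring construction and brings ring B in as a ready-made arene by acyl C–O coupling.
- It sets out from 6 and comes back at 12.
- Selective 4-O-benzylation of 6 (BnBr, K2CO3, acetone) gives methyl 4-(benzyloxy)-2-hydroxy-6-methylbenzoate F1.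
- Methylation of the chelated phenol (MeI, K2CO3, DMF) gives methyl 4-(benzyloxy)-2-methoxy-6-methylbenzoate F2.
- Forcing saponification (KOH, aq. DMSO, 100 °C) gives 4-(benzyloxy)-2-methoxy-6-methylbenzoic acid F3.
- Mixed-anhydride coupling with a second portion of 6 (trifluoroacetic anhydride, toluene, rt) gives methyl 4-{[4-(benzyloxy)-2-methoxy-6-methylbenzoyl]oxy}-2-hydroxy-6-methylbenzoate F4.
- Hydrogenolysis (H2, Pd/C, EtOAc) then gives 12.

Step 6. The same slow cycloaddition now meets a substrate with two depside bonds, so acyl migration or ester cleavage during the long heating and incomplete extrusion are the likely failures. The fallback builds ring A by acylketene capture and polyketide-type aldol aromatisation instead of a cycloaddition.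
- It sets out from 12, so step 5 is bypassed too, and comes back at 17.
- Commercial 2,2,6-trimethyl-4H-1,3-dioxin-4-one is deprotonated (LiHMDS, THF, −78 °C) and C-acetylated (AcCl) to 2,2-dimethyl-6-(2-oxopropyl)-4H-1,3-dioxin-4-one F5.
- The dianion of F5 (LDA, 2 equiv) is acylated with N-methoxy-N-methylacetamide to 2,2-dimethyl-6-(2,4-dioxopentyl)-4H-1,3-dioxin-4-one F6.
- Heating F6 with 12 in toluene at 110 °C releases 3,5,7-trioxooct-1-en-1-one (the acylketene) F7.
- The free 4-OH of ring B traps F7 to give the aryl 3,5,7-trioxooctanoate F8.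
- Mild base (Et3N, CH2Cl2, rt) and then dilute acid close C2 onto the C7 carbonyl, and dehydration gives 17.

Step 1. Kinetic control in the enolisation may be lost through equilibration towards the γ-deprotonated, linearly conjugated dienolate. The diene may also isomerise under traces of acid or hydrolyse on isolation. Any of these would swap the positions of OMe and OH in ring B. The fallback uses an acyclic ketene acetal diene, in which the oxygen pattern is fixed by constitution and aromatisation occurs by elimination instead of alkene extrusion.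
- It sets out from 8 (silylated in the flask to 9 as in step 4) and comes back at 11, which the work-up of step 4 turns into 12.
- Acylation of commercial 1,1-dimethoxyethene (2 equiv, the second as HCl trap) with acetyl chloride gives 4,4-dimethoxybut-3-en-2-one F9.
- Silylation (TMSCl, Et3N, cat. ZnCl2, benzene) gives 1,1-dimethoxy-3-(trimethylsilyloxy)buta-1,3-diene F10.
- Diels–Alder reaction of F10 with 9 (toluene, 110 °C) gives the 6,6-dimethoxy-2-methyl-4-(trimethylsilyloxy)cyclohexa-1,4-diene-1-carboxylate adduct F11.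
- F11 loses methanol on further heating to give 11.

**Further compounds**
F1 | step 4 | methyl 4-(benzyloxy)-2-hydroxy-6-methylbenzoate | COC(=O)c1c(C)cc(OCc2ccccc2)cc1O
F2 | step 4 | methyl 4-(benzyloxy)-2-methoxy-6-methylbenzoate | COC(=O)c1c(C)cc(OCc2ccccc2)cc1OC
F3 | step 4 | 4-(benzyloxy)-2-methoxy-6-methylbenzoic acid | OC(=O)c1c(C)cc(OCc2ccccc2)cc1OC
F4 | step 4 | methyl 4-{[4-(benzyloxy)-2-methoxy-6-methylbenzoyl]oxy}-2-hydroxy-6-methylbenzoate | COC(=O)c1c(C)cc(OC(=O)c2c(C)cc(OCc3ccccc3)cc2OC)cc1O
F5 | step 6 | 2,2-dimethyl-6-(2-oxopropyl)-4H-1,3-dioxin-4-one | CC(=O)CC1=CC(=O)OC(C)(C)O1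
F6 | step 6 | 2,2-dimethyl-6-(2,4-dioxopentyl)-4H-1,3-dioxin-4-one | CC(=O)CC(=O)CC1=CC(=O)OC(C)(C)O1
F7 | step 6 | 3,5,7-trioxooct-1-en-1-one (acylketene) | CC(=O)CC(=O)CC(=O)C=C=O
F8 | step 6 | 3,5,7-trioxooctanoate of the ring B 4-OH of 12 | CC(=O)CC(=O)CC(=O)CC(=O)Oc1cc(C)c(C(=O)Oc2cc(C)c(C(=O)OC)c(O)c2)c(OC)c1
F9 | step 1 | 4,4-dimethoxybut-3-en-2-one | CC(=O)C=C(OC)OC
F10 | step 1 | 1,1-dimethoxy-3-(trimethylsilyloxy)buta-1,3-diene | C=C(O[Si](C)(C)C)C=C(OC)OC
F11 | step 1 | 4-(methoxycarbonyl)-3-methyl-5-(trimethylsilyloxy)phenyl 6,6-dimethoxy-2-methyl-4-(trimethylsilyloxy)cyclohexa-1,4-diene-1-carboxylate | COC1(OC)C=C(O[Si](C)(C)C)CC(C)=C1C(=O)Oc1cc(C)c(C(=O)OC)c(O[Si](C)(C)C)c1
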